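**Plan**

- Retrosynthesis: the acid-labile groups (two MOM ethers, one tert-butyl ester) and the resolution come last. The C2 methyl ester / C3 acid pair is traced back to a five-membered cyclic anhydride, whose ring O–C(=O) bond is not in the target. Ring B is then cut at C4–C4a and C2–C3 to a mixed anhydride of propiolic acid with a (Z)-3-aryl-3-pyranonylacrylic acid. That acid is cut at its two C(sp2)–C(sp2) bonds to a 3-bromo-2-pyranone ester, acrylic acid and a protected 4-bromocatechol.
- Forward: the pyranone ring is bought and brominated; the acrylic chain and then the arene are joined by two Heck reactions; the acid is tied to propiolic acid as an anhydride; ring B and the anhydride ring close together in one thermal dehydro-Diels–Alder step; methanol opens the tether.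
- Enabling feature: C2=C1 together with the C8a=C4a bond of the catechol ring (ring A) is a styrene-type diene whose terminus C4a lies para to the C7 oxygen. The carboxyl carbons on C2 and C3 sit where a three-atom anhydride bridge can hold the alkyne C3≡C4 under that diene.
- Stereochemistry: C2 arises in the cycloaddition and C1 in the proton shift that restores the arene, both racemic. C2 is then equilibrated to the trans half ester after tether opening. The (1R,2R) enantiomer is obtained by resolution on a chiral stationary phase; the route contains no asymmetric step.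

Key step: step 6

Remarks
- Locants: C1 carries the pyranone, C2 the methyl ester, C3 the free acid, C4 is the vinylic CH, C4a/C8a are the ring-fusion carbons, the oxygens sit on C6 and C7; ring B is the dihydro ring.
- Assumption: 2-oxo-2H-pyran-6-carboxylic acid is taken as purchasable, like acrylic acid, propiolic acid and 4-bromocatechol.
- Racemic compounds are drawn as the enantiomer that is carried on; "rac" in the name marks them.

**Route**

Step 1
Reactants: 1 2-oxo-2H-pyran-6-carboxylic acid
Product: 2 tert-butyl 2-oxo-2H-pyran-6-carboxylate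
Conditions: Cl3CC(=NH)Ot-Bu (2.5 equiv), BF3·OEt2 (5 mol %), CH2Cl2/cyclohexane, rt
Reagents that add atoms: tert-butyl 2,2,2-trichloroacetimidate, CC(C)(C)OC(=N)C(Cl)(Cl)Cl
Why: Acid-catalysed transfer of a tert-butyl cation from the imidate to the carboxylic acid (trichloroacetimidate esterification) forms the ester without any base or nucleophile that would open the 2-pyranone, and the tert-butyl ester later leaves under the same acid that removes the MOM groups.

Step 2
Reactants: 2 tert-butyl 2-oxo-2H-pyran-6-carboxylate
Product: 3 tert-butyl 3-bromo-2-oxo-2H-pyran-6-carboxylate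
Conditions: Br2 (1.05 equiv), CH2Cl2, 0 °C to rt; then Et3N (1.2 equiv), 0 °C
Reagents that add atoms: bromine, BrBr
Why: Bromination–dehydrobromination of a 2-pyranone: bromine attacks C3, the end of the O1–C6=C5–C4=C3 dienol-ether system whose other nucleophilic site C5 is deactivated by the C6 ester, and Et3N then removes HBr through the acidic C3–H to restore the ring as the 3-bromide.

Step 3
Reactants: 3 tert-butyl 3-bromo-2-oxo-2H-pyran-6-carboxylate, 4 acrylic acid
Product: 5 (2E)-3-[6-(tert-butoxycarbonyl)-2-oxo-2H-pyran-3-yl]prop-2-enoic acid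
Conditions: 4 (1.5 equiv), Pd(OAc)2 (5 mol %), P(o-tol)3 (10 mol %), Et3N (3 equiv), MeCN, 80 °C; aq. citric acid
Reagents that add atoms: none
Why: Mizoroki–Heck reaction: the C3–Br bond, an α-bromo enoate, adds readily to zerovalent palladium, acrylate inserts with the pyranone on its unsubstituted carbon, and syn β-hydride elimination gives the E acid, while the tertiary amine base leaves the lactone alone.

Step 4
Reactants: 6 4-bromobenzene-1,2-diol
Product: 7 4-bromo-1,2-bis(methoxymethoxy)benzene
Conditions: MOMCl (2.5 equiv), i-Pr2NEt (3 equiv), CH2Cl2, 0 °C to rt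
Reagents that add atoms: chloromethyl methyl ether, COCCl
Why: Double O-alkylation of the catechol with the reactive α-chloro ether (MOM protection) gives acetals that survive base, palladium and heat, shield the ring position next to them in step 6 and are cleaved by TFA at the end.

Step 5
Reactants: 5 (2E)-3-[6-(tert-butoxycarbonyl)-2-oxo-2H-pyran-3-yl]prop-2-enoic acid, 7 4-bromo-1,2-bis(methoxymethoxy)benzene
Product: 8 (2Z)-3-[3,4-bis(methoxymethoxy)phenyl]-3-[6-(tert-butoxycarbonyl)-2-oxo-2H-pyran-3-yl]prop-2-enoic acid
Conditions: 7 (1.3 equiv), Pd2(dba)3 (2.5 mol %), [HP(t-Bu)3]BF4 (10 mol %), Cy2NMe (3 equiv), 1,4-dioxane, 100 °C; aq. citric acid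
Reagents that add atoms: none
Why: Second Mizoroki–Heck reaction on the β-substituted acrylic acid: the aryl group adds to the β-carbon and palladium to the α-carbon, and after bond rotation syn β-hydride elimination leaves the incoming aryl trans to the carboxyl group and the pyranone cis to it, which is the Z geometry that step 6 needs; the bulky electron-rich phosphine is chosen for the electron-rich bromide and the hindered alkene.

Step 6
Reactants: 8 (2Z)-3-[3,4-bis(methoxymethoxy)phenyl]-3-[6-(tert-butoxycarbonyl)-2-oxo-2H-pyran-3-yl]prop-2-enoic acid, 9 propiolic acid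
Product: 12 rac-1-[6-(tert-butoxycarbonyl)-2-oxo-2H-pyran-3-yl]-6,7-bis(methoxymethoxy)-1,2-dihydronaphthalene-2,3-dicarboxylic anhydride (both C2 epimers), via mixed anhydride 10 (not isolated), via isotoluene cycloadduct 11 (not isolated)
Conditions: 9 (3 equiv), DCC (2 equiv), CH2Cl2, 0 °C; filter; then PhMe, 2,6-lutidine (0.2 equiv), 90 °C
Reagents that add atoms: none
Why: DCC condenses 8 with 9 to the mixed anhydride 10, whose C(=O)–O–C(=O) bridge holds the ynoate under the styrene-type diene C2=C1–C8a=C4a; a thermal, asynchronous [4+2] cycloaddition (intramolecular dehydro-Diels–Alder reaction) joins the nucleophilic terminus C4a, para to the C7 oxygen, to the ynoate β-carbon C4 and joins C2 to C3, giving isotoluene 11, whose C4a–H is carried to C1 by the lutidine/lutidinium pair so that the arene is restored and 12 results. The closest known reaction type is the thermal intramolecular dehydro-Diels–Alder reaction of styrene-ynes such as cinnamyl propiolates and of arylpropiolic anhydrides, which gives aryl(dihydro)naphthalene lactones and anhydrides. Ring B is closed by the cycloaddition itself, since both new bonds lie in it, and the five-membered anhydride ring is closed by the C2–C3 bond as the fused ring of an intramolecular Diels–Alder reaction whose three-atom tether starts at the diene terminus. C2 and the transient C4a centre are set by suprafacial addition with H-2 and H-4a cis and without facial bias, hence racemic, and C1 is set in the proton shift; neither needs control here because C2 is equilibrated in step 7 and the enantiomers are separated in step 8. The step needs three selectivities: the arene rather than the pyranone as the second π bond of the diene, secured by the Z geometry that puts the arene trans and the pyranone cis to the tether carbonyl; bond formation at the ring carbon that becomes C4a rather than at the one between the side chain and the neighbouring OMOM group, secured by that flanking MOM ether; and proton shift rather than loss of H2 to the naphthalene, secured by the base shuttle and the moderate temperature.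

Step 7
Reactants: 12 rac-1-[6-(tert-butoxycarbonyl)-2-oxo-2H-pyran-3-yl]-6,7-bis(methoxymethoxy)-1,2-dihydronaphthalene-2,3-dicarboxylic anhydride (both C2 epimers)
Product: 14 rac-(1R*,2R*)-1-[6-(tert-butoxycarbonyl)-2-oxo-2H-pyran-3-yl]-2-(methoxycarbonyl)-6,7-bis(methoxymethoxy)-1,2-dihydronaphthalene-3-carboxylic acid, via cis half ester 13 (not isolated)
Conditions: MeOH (10 equiv), i-Pr2NEt (1.2 equiv), CH2Cl2, 0 °C to rt; evaporate; DBU (1.5 equiv), CH2Cl2, rt; aq. citric acid
Reagents that add atoms: methanol, CO
Why: Alcoholysis of the unsymmetrical anhydride takes place at the saturated C2 carbonyl, because the C3 carbonyl is deactivated by conjugation with the C3=C4–arene system, and gives the C2 methyl ester and the C3 acid; DBU then epimerises C2 through the ester dienolate to the thermodynamically preferred trans half ester, in which the pyranone at C1 and the ester at C2 are both pseudoaxial and so avoid H8 and the C3 carboxyl group.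

Step 8
Reactants: 14 rac-(1R*,2R*)-1-[6-(tert-butoxycarbonyl)-2-oxo-2H-pyran-3-yl]-2-(methoxycarbonyl)-6,7-bis(methoxymethoxy)-1,2-dihydronaphthalene-3-carboxylic acid
Product: 15 (1R,2R)-1-[6-(tert-butoxycarbonyl)-2-oxo-2H-pyran-3-yl]-2-(methoxycarbonyl)-6,7-bis(methoxymethoxy)-1,2-dihydronaphthalene-3-carboxylic acid
Conditions: preparative SFC, amylose tris(3,5-dimethylphenylcarbamate) stationary phase, CO2/MeOH with 0.1 % HCO2H, 35 °C
Reagents that add atoms: none
Why: Chromatographic resolution on a chiral stationary phase separates the two enantiomers of the carboxylic acid without any chemical change, and the (1R,2R) fraction is to be identified by comparing the ECD curve of an aliquot taken through step 9 with the calculated curve.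

Step 9
Reactants: 15 (1R,2R)-1-[6-(tert-butoxycarbonyl)-2-oxo-2H-pyran-3-yl]-2-(methoxycarbonyl)-6,7-bis(methoxymethoxy)-1,2-dihydronaphthalene-3-carboxylic acid
Product: 16 (1R,2R)-1-(6-carboxy-2-oxo-2H-pyran-3-yl)-6,7-dihydroxy-2-(methoxycarbonyl)-1,2-dihydronaphthalene-3-carboxylic acid (CNP0239263.1)
Conditions: TFA/CH2Cl2/H2O (10:10:1), 0 °C to rt
Reagents that add atoms: none
Why: Acidolysis: TFA ionises the tert-butyl ester (isobutene is lost) and hydrolyses both MOM acetals through oxocarbenium ions, while the methyl ester, the pyranone, the C3=C4 bond and, in the absence of base, both stereocentres are left untouched.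

**Compound list**

1 | 2-oxo-2H-pyran-6-carboxylic acid | O=C(O)c1cccc(=O)o1 | starting material
2 | tert-butyl 2-oxo-2H-pyran-6-carboxylate | CC(C)(C)OC(=O)c1cccc(=O)o1 | intermediate
3 | tert-butyl 3-bromo-2-oxo-2H-pyran-6-carboxylate | CC(C)(C)OC(=O)c1ccc(Br)c(=O)o1 | intermediate
4 | acrylic acid | C=CC(=O)O | starting material
5 | (2E)-3-[6-(tert-butoxycarbonyl)-2-oxo-2H-pyran-3-yl]prop-2-enoic acid | O=C(O)/C=C/c1ccc(C(=O)OC(C)(C)C)oc1=O | intermediate
6 | 4-bromobenzene-1,2-diol | Oc1ccc(Br)cc1O | starting material
7 | 4-bromo-1,2-bis(methoxymethoxy)benzene | COCOc1ccc(Br)cc1OCOC | intermediate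
8 | (2Z)-3-[3,4-bis(methoxymethoxy)phenyl]-3-[6-(tert-butoxycarbonyl)-2-oxo-2H-pyran-3-yl]prop-2-enoic acid (aryl trans to CO2H) | O=C(O)/C=C(/c1ccc(OCOC)c(OCOC)c1)c1ccc(C(=O)OC(C)(C)C)oc1=O | intermediate
9 | propiolic acid | C#CC(=O)O | starting material
10 | mixed anhydride of 8 with propiolic acid, Z alkene retained | C#CC(=O)OC(=O)/C=C(/c1ccc(OCOC)c(OCOC)c1)c1ccc(C(=O)OC(C)(C)C)oc1=O | intermediate
11 | rac-isotoluene cycloadduct: 1-[6-(tert-butoxycarbonyl)-2-oxo-2H-pyran-3-yl]-6,7-bis(methoxymethoxy)-2,4a-dihydronaphthalene-2,3-dicarboxylic anhydride, C1=C8a double bond, H-2 and H-4a cis | O=C1OC(=O)C2=C[C@H]3C=C(OCOC)C(OCOC)=CC3=C(c3ccc(C(=O)OC(C)(C)C)oc3=O)[C@@H]12 | intermediate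
12 | rac-1-[6-(tert-butoxycarbonyl)-2-oxo-2H-pyran-3-yl]-6,7-bis(methoxymethoxy)-1,2-dihydronaphthalene-2,3-dicarboxylic anhydride, both C2 epimers, C1 as drawn | O=C1OC(=O)C2=Cc3cc(OCOC)c(OCOC)cc3[C@H](c3ccc(C(=O)OC(C)(C)C)oc3=O)C12 | intermediate
13 | rac-(1R*,2S*) cis half ester: 1-[6-(tert-butoxycarbonyl)-2-oxo-2H-pyran-3-yl]-2-(methoxycarbonyl)-6,7-bis(methoxymethoxy)-1,2-dihydronaphthalene-3-carboxylic acid | COC(=O)[C@@H]1C(C(=O)O)=Cc2cc(OCOC)c(OCOC)cc2[C@@H]1c1ccc(C(=O)OC(C)(C)C)oc1=O | intermediate
14 | rac-(1R*,2R*) trans half ester of the same constitution | COC(=O)[C@H]1C(C(=O)O)=Cc2cc(OCOC)c(OCOC)cc2[C@@H]1c1ccc(C(=O)OC(C)(C)C)oc1=O | intermediate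
15 | (1R,2R) trans half ester, single enantiomer | COC(=O)[C@H]1C(C(=O)O)=Cc2cc(OCOC)c(OCOC)cc2[C@@H]1c1ccc(C(=O)OC(C)(C)C)oc1=O | intermediate
16 | (1R,2R)-1-(6-carboxy-2-oxo-2H-pyran-3-yl)-6,7-dihydroxy-2-(methoxycarbonyl)-1,2-dihydronaphthalene-3-carboxylic acid | COC(=O)[C@H]1C(C(=O)O)=Cc2cc(O)c(O)cc2[C@@H]1c1ccc(C(=O)O)oc1=O | target

**Totals and risks**

Total steps: 9. Longest linear sequence: 8 steps (1 → 2 → 3 → 5 → 8 → 12 → 14 → 15 → 16); step 4 lies on the side branch.

Most likely to fail, riskiest first:

1. Step 6. What may go wrong: disproportionation of the mixed anhydride into the two symmetric anhydrides and oligomerisation of the terminal ynoate before cycloaddition; a sluggish cycloaddition because the 1,1-disubstituted styrene cannot become planar; loss of H2 from the cycloadduct instead of the proton shift. Fallback, setting out from 7 (with 9 and 5) and coming back at 12: the roles of diene and dienophile are exchanged. Bromide 7 is coupled with propiolic acid 9 in a Sonogashira-type reaction (Pd(PPh3)4, DBU, DMSO, 40 °C) to 3-[3,4-bis(methoxymethoxy)phenyl]prop-2-ynoic acid F1. F1 and the E acid 5 are condensed with DCC (CH2Cl2, 0 °C) to the mixed arylpropiolic acrylic anhydride F2, in which the arylalkyne is the diene and the acrylate C=C the dienophile. On warming in toluene F2 should cyclise by the classical dehydro-Diels–Alder reaction of arylpropiolic anhydrides and, after the proton shift that restores the arene, give anhydride 12. Suprafacial addition to the E alkene should give the 1,2-trans relation directly. The route continues with step 7.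

2. Step 5. What may go wrong: slow insertion of the hindered, β-substituted acrylic acid into the aryl–palladium bond and E/Z scrambling by re-addition of palladium hydride. Fallback, setting out from 3 (with 9 and 7) and coming back at 8: the alkene is made by stereospecific syn-hydroarylation of an alkyne. Propiolic acid 9 is esterified with 2-(trimethylsilyl)ethanol (DCC, CH2Cl2, 0 °C) to 2-(trimethylsilyl)ethyl prop-2-ynoate F3. Sonogashira coupling of 3 with F3 (Pd(PPh3)2Cl2, CuI, K2CO3, THF, rt) gives the pyranonyl alkynoate F4. Bromide 7 is converted by bromine–lithium exchange and borylation (n-BuLi, THF, −78 °C; B(OMe)3; aq. NH4Cl) into [3,4-bis(methoxymethoxy)phenyl]boronic acid F5. CuOAc-catalysed addition of F5 to F4 (MeOH, rt) places the aryl group on the β-carbon, syn to the new hydrogen and trans to the ester, and gives the 2-(trimethylsilyl)ethyl ester F6 of acid 8. Bu4NF (THF, 0 °C) then frees acid 8.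

3. Step 7. What may go wrong: incomplete epimerisation at C2 of the carboxylate, or migration of the C3=C4 double bond and opening of the pyranone lactone under the amount of DBU needed. Fallback, setting out from 13 (the crude half ester before the DBU treatment) and coming back at 14: the acid is masked for the equilibration. Half ester 13 is esterified with allyl alcohol (DCC, cat. DMAP, CH2Cl2, 0 °C) to the cis allyl methyl diester F7. Without the carboxylate the C2–H is much more acidic, so a catalytic amount of DBU at 0 °C should suffice to equilibrate it to the trans allyl methyl diester F8. Pd(PPh3)4/PhSiH3 (CH2Cl2, rt) then removes the allyl group and returns trans half ester 14.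

**Further compounds**

F1 | step 6 | 3-[3,4-bis(methoxymethoxy)phenyl]prop-2-ynoic acid | OC(=O)C#Cc1ccc(OCOC)c(OCOC)c1
F2 | step 6 | mixed anhydride of F1 with (2E)-acid 5 | O=C(C#Cc1ccc(OCOC)c(OCOC)c1)OC(=O)/C=C/c1ccc(C(=O)OC(C)(C)C)oc1=O
F3 | step 5 | 2-(trimethylsilyl)ethyl prop-2-ynoate | C#CC(=O)OCC[Si](C)(C)C
F4 | step 5 | tert-butyl 2-oxo-3-{3-oxo-3-[2-(trimethylsilyl)ethoxy]prop-1-yn-1-yl}-2H-pyran-6-carboxylate | CC(C)(C)OC(=O)c1ccc(C#CC(=O)OCC[Si](C)(C)C)c(=O)o1
F5 | step 5 | [3,4-bis(methoxymethoxy)phenyl]boronic acid | OB(O)c1ccc(OCOC)c(OCOC)c1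
F6 | step 5 | 2-(trimethylsilyl)ethyl (2Z)-3-[3,4-bis(methoxymethoxy)phenyl]-3-[6-(tert-butoxycarbonyl)-2-oxo-2H-pyran-3-yl]prop-2-enoate | C[Si](C)(C)CCOC(=O)/C=C(/c1ccc(OCOC)c(OCOC)c1)c1ccc(C(=O)OC(C)(C)C)oc1=O
F7 | step 7 | rac-(1R*,2S*) cis 3-allyl 2-methyl diester of the protected dihydronaphthalene diacid | COC(=O)[C@@H]1C(C(=O)OCC=C)=Cc2cc(OCOC)c(OCOC)cc2[C@@H]1c1ccc(C(=O)OC(C)(C)C)oc1=O
F8 | step 7 | rac-(1R*,2R*) trans 3-allyl 2-methyl diester of the protected dihydronaphthalene diacid | COC(=O)[C@H]1C(C(=O)OCC=C)=Cc2cc(OCOC)c(OCOC)cc2[C@@H]1c1ccc(C(=O)OC(C)(C)C)oc1=O
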